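**Retrosynthetic overview**
1. Germacrane locants are used: C4(C15H2O‑angelate)=C5, C6‑OH, C7‑iPr, C8‑OAc, C9H2, C10(C14H3)=C1, C2H2, C3H2. The target is (6S,7S,8S), both ring alkenes are trans within the ring, and the single ten‑membered ring is closed last.
2. Key cut, C5–C6 (last step, ring closure). O15 and O6 are 1,4‑related (dissonant). C5 is the a3 terminus of the allylic angelate and C6 is an a1 aldehyde. C5–I is therefore inverted into a d3 alkenylchromium (sp2 homoenolate equivalent). Its addition frees 6‑OH with both esters already in place.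
3. C7–C8: an auxiliary‑controlled syn titanium aldol of an isovaleryl thiazolidinethione sets C7 and C8. The same acyl group is then reduced directly to the C6 aldehyde.
4. C3–C4 and C5–I: anti‑carbomagnesiation of propargyl alcohol followed by iodinolysis fixes the C4=C5 geometry. The angelate is put on C15 by Mitsunobu alkylation of the carboxylate.
5. C10=C1 (E): zirconium‑catalysed methylalumination of a butynyl silyl ether, and the alanate then opens oxirane (C2, C3).

Assumption: the (S)‑valinol‑derived oxazoline–sulfonamide ligand is taken to direct alkenyl transfer to the Si face of aldehyde 22. If a test run shows the opposite sense, its (R)‑antipode is used and nothing else changes.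

**Step 1**
Reactants: 1 tert‑butyl(but‑3‑yn‑1‑yloxy)dimethylsilane; 2 oxirane
Product: 5 (E)‑6‑[(tert‑butyldimethylsilyl)oxy]‑4‑methylhex‑3‑en‑1‑ol, via alkenyldimethylalane 3 (not isolated), via lithium alkenylalanate 4 (not isolated)
Conditions: Me3Al (2.5 equiv), Cp2ZrCl2 (0.25 equiv), CH2Cl2, 0 °C to rt; volatiles off; n‑BuLi (1.0 equiv), hexane/THF, −78 to 0 °C; 2 (3 equiv), THF, −78 °C to rt; aq. work‑up
Reagents that add atoms: trimethylaluminium, C[Al](C)C
Why: Negishi zirconium‑catalysed methylalumination adds CH3 and Al syn across the terminal alkyne with CH3 on the internal carbon, which fixes the E geometry of C10=C1, and the more nucleophilic alanate 4 opens oxirane with retention at the alkenyl carbon to add C2 and C3.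

**Step 2**
Reactants: 5 (E)‑6‑[(tert‑butyldimethylsilyl)oxy]‑4‑methylhex‑3‑en‑1‑ol
Product: 6 (E)‑[(6‑bromo‑3‑methylhex‑3‑en‑1‑yl)oxy](tert‑butyl)dimethylsilane
Conditions: CBr4, PPh3, CH2Cl2, 0 °C
Reagents that add atoms: carbon tetrabromide, BrC(Br)(Br)Br
Why: Appel reaction, an SN2 displacement of the oxyphosphonium salt of a primary alcohol under neutral conditions that leave the silyl ether and the trisubstituted alkene alone.

**Step 3**
Reactants: 6 (E)‑[(6‑bromo‑3‑methylhex‑3‑en‑1‑yl)oxy](tert‑butyl)dimethylsilane; 7 prop‑2‑yn‑1‑ol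
Product: 11 (2Z,5E)‑8‑[(tert‑butyldimethylsilyl)oxy]‑2‑(iodomethylidene)‑6‑methyloct‑5‑en‑1‑ol, via Grignard reagent 8 (not isolated), via chloromagnesium propargyl alkoxide 9 (not isolated), via oxamagnesacyclopentene 10 (not isolated)
Conditions: 6, Mg, THF, 40 °C; separately 7 (1.5 equiv), i‑PrMgCl (1.0 equiv per 7), Et2O/THF, 0 °C; combine, CuI (15 mol %), rt, 18 h; I2, THF, −40 to 0 °C; aq. work‑up
Reagents that add atoms: iodine, II
Why: Copper‑catalysed anti‑carbomagnesiation of a propargylic alkoxide (Duboudin–Jousseaume reaction) puts the alkyl group on the internal carbon and magnesium on the terminal carbon inside the five‑membered chelate 10, so iodinolysis with retention gives only the alkene with iodine cis to CH2OH, the C4=C5 geometry of the target.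

**Step 4**
Reactants: 11 (2Z,5E)‑8‑[(tert‑butyldimethylsilyl)oxy]‑2‑(iodomethylidene)‑6‑methyloct‑5‑en‑1‑ol; 12 angelic acid, (Z)‑2‑methylbut‑2‑enoic acid
Product: 13 (2Z,5E)‑8‑[(tert‑butyldimethylsilyl)oxy]‑2‑(iodomethylidene)‑6‑methyloct‑5‑en‑1‑yl (Z)‑2‑methylbut‑2‑enoate
Conditions: PPh3, DIAD, THF, 0 °C
Reagents that add atoms: none
Why: Mitsunobu esterification activates the primary allylic alcohol and not the acid, so angelate acts only as a carboxylate nucleophile (SN2 at C15) and the Z to E drift known for activated angeloyl species is avoided.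

**Step 5**
Reactants: 13 (2Z,5E)‑8‑[(tert‑butyldimethylsilyl)oxy]‑2‑(iodomethylidene)‑6‑methyloct‑5‑en‑1‑yl (Z)‑2‑methylbut‑2‑enoate
Product: 14 (2Z,5E)‑8‑hydroxy‑2‑(iodomethylidene)‑6‑methyloct‑5‑en‑1‑yl (Z)‑2‑methylbut‑2‑enoate
Conditions: HF·pyridine, pyridine/THF, 0 °C to rt
Reagents that add atoms: none
Why: Fluoride‑driven cleavage of a primary silyl ether under buffered, mildly acidic conditions that touch neither the angelate nor the alkenyl iodide.

**Step 6**
Reactants: 14 (2Z,5E)‑8‑hydroxy‑2‑(iodomethylidene)‑6‑methyloct‑5‑en‑1‑yl (Z)‑2‑methylbut‑2‑enoate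
Product: 15 (2Z,5E)‑2‑(iodomethylidene)‑6‑methyl‑8‑oxooct‑5‑en‑1‑yl (Z)‑2‑methylbut‑2‑enoate
Conditions: Dess–Martin periodinane, pyridine, CH2Cl2, 0 °C; used crude
Reagents that add atoms: none
Why: Dess–Martin oxidation buffered with pyridine is neutral and fast enough to give the β,γ‑unsaturated aldehyde without migration of C10=C1 into conjugation.

**Step 7**
Reactants: 16 (S)‑4‑benzyl‑1,3‑thiazolidine‑2‑thione; 17 3‑methylbutanoyl chloride
Product: 18 (S)‑1‑(4‑benzyl‑2‑thioxo‑1,3‑thiazolidin‑3‑yl)‑3‑methylbutan‑1‑one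
Conditions: Et3N, DMAP (5 mol %), CH2Cl2, 0 °C to rt
Reagents that add atoms: none
Why: Simple N‑acylation of the acidic thiazolidinethione NH gives an activated imide that serves both as aldol platform and as latent aldehyde.

**Step 8**
Reactants: 18 (S)‑1‑(4‑benzyl‑2‑thioxo‑1,3‑thiazolidin‑3‑yl)‑3‑methylbutan‑1‑one; 15 (2Z,5E)‑2‑(iodomethylidene)‑6‑methyl‑8‑oxooct‑5‑en‑1‑yl (Z)‑2‑methylbut‑2‑enoate
Product: 20 (S)‑4‑benzyl‑3‑[(2R,3S,5E,9Z)‑9‑(angeloyloxymethyl)‑3‑hydroxy‑10‑iodo‑5‑methyl‑2‑(propan‑2‑yl)deca‑5,9‑dienoyl]‑1,3‑thiazolidine‑2‑thione, via chlorotitanium Z‑enolate 19 (not isolated)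
Conditions: 18 (1.2 equiv), TiCl4 (1.1 equiv per 18), i‑Pr2NEt (1.1 equiv per 18), CH2Cl2, 0 °C, 40 min; 15, −78 °C; aq. NH4Cl
Reagents that add atoms: none
Why: Crimmins titanium aldol, in which one equivalent each of TiCl4 and amine keeps the thione sulfur on titanium, so the chelated chair transition state of Z‑enolate 19 gives the "non‑Evans" syn adduct and sets C7 (2R here, S in the target after the priority change) and C8 (S) in one step.

**Step 9**
Reactants: 20 syn‑aldol adduct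
Product: 21 (S)‑4‑benzyl‑3‑[(2R,3S,5E,9Z)‑3‑acetoxy‑9‑(angeloyloxymethyl)‑10‑iodo‑5‑methyl‑2‑(propan‑2‑yl)deca‑5,9‑dienoyl]‑1,3‑thiazolidine‑2‑thione
Conditions: Ac2O, pyridine, DMAP (5 mol %), CH2Cl2, 0 °C
Reagents that add atoms: acetic anhydride, CC(=O)OC(C)=O
Why: Standard acylation places the C8 acetate before the C6 oxygen exists, so two secondary alcohols never have to be told apart, and no stereocentre is touched.

**Step 10**
Reactants: 21 acetoxy thioimide
Product: 22 (2R,3S,5E,9Z)‑3‑acetoxy‑9‑(angeloyloxymethyl)‑10‑iodo‑5‑methyl‑2‑(propan‑2‑yl)deca‑5,9‑dienal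
Conditions: LiAlH(Ot‑Bu)3 (1.2 equiv), THF, −78 to −20 °C; cold aq. work‑up; short silica plug, used at once
Reagents that add atoms: none
Why: Partial reduction of an N‑acylthiazolidinethione (Izawa–Mukaiyama aldehyde synthesis), in which the activated imide takes one hydride to give a stable tetrahedral aluminate that collapses to the aldehyde only on work‑up, while acetate, angelate and alkenyl iodide are inert to this mild hydride.

**Step 11**
Reactants: 22 iodo aldehyde
Product: 24 [(1Z,3S,4S,5S,7E)‑5‑acetoxy‑3‑hydroxy‑7‑methyl‑4‑(propan‑2‑yl)cyclodeca‑1,7‑dien‑1‑yl]methyl (Z)‑2‑methylbut‑2‑enoate, via alkenylchromium dichloride 23 (not isolated)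
Conditions: CrCl2 (10 equiv), (S)‑N‑[2‑(4‑isopropyl‑4,5‑dihydrooxazol‑2‑yl)‑6‑methylphenyl]methanesulfonamide (11 equiv), Et3N (11 equiv), THF, rt, 1 h; NiCl2·(2,9‑dimethyl‑1,10‑phenanthroline) (0.2 equiv); 22 by syringe pump over 10 h to 2 mM, rt; aq. potassium serinate
Reagents that add atoms: none
Why: Nozaki–Hiyama–Kishi macrocyclisation, in which zerovalent nickel inserts into C5–I with retention, transmetalation to trivalent chromium gives 23, a d3 (homoenolate‑type) nucleophile at a carbon that is by nature an acceptor, and 23 adds only to the aldehyde, with C6 set as S by the chiral sulfonamide–chromium complex directing attack to the Si face, in line with the polar 1,3‑anti preference of a β‑acyloxy aldehyde.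

**Compound list**
1 | tert‑butyl(but‑3‑yn‑1‑yloxy)dimethylsilane | C#CCCO[Si](C)(C)C(C)(C)C | starting material
2 | oxirane | C1CO1 | starting material
3 | (E)‑{4‑[(tert‑butyldimethylsilyl)oxy]‑2‑methylbut‑1‑en‑1‑yl}dimethylalane (not isolated) | C[Al](C)/C=C(\C)CCO[Si](C)(C)C(C)(C)C | intermediate
4 | lithium butyl{(E)‑4‑[(tert‑butyldimethylsilyl)oxy]‑2‑methylbut‑1‑en‑1‑yl}dimethylalanate (not isolated) | [Li+].CCCC[Al-](C)(C)/C=C(\C)CCO[Si](C)(C)C(C)(C)C | intermediate
5 | (E)‑6‑[(tert‑butyldimethylsilyl)oxy]‑4‑methylhex‑3‑en‑1‑ol | OCC/C=C(\C)CCO[Si](C)(C)C(C)(C)C | intermediate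
6 | (E)‑[(6‑bromo‑3‑methylhex‑3‑en‑1‑yl)oxy](tert‑butyl)dimethylsilane | BrCC/C=C(\C)CCO[Si](C)(C)C(C)(C)C | intermediate
7 | prop‑2‑yn‑1‑ol | C#CCO | starting material
8 | {(E)‑6‑[(tert‑butyldimethylsilyl)oxy]‑4‑methylhex‑3‑en‑1‑yl}magnesium bromide (not isolated) | Br[Mg]CC/C=C(\C)CCO[Si](C)(C)C(C)(C)C | intermediate
9 | chloromagnesium prop‑2‑yn‑1‑olate (not isolated) | C#CCO[Mg]Cl | intermediate
10 | 4‑substituted 1‑oxa‑2‑magnesacyclopent‑3‑ene, Mg bound to C5 and O15 (not isolated) | [Mg]1OCC(CC/C=C(\C)CCO[Si](C)(C)C(C)(C)C)=C1 | intermediate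
11 | (2Z,5E)‑8‑[(tert‑butyldimethylsilyl)oxy]‑2‑(iodomethylidene)‑6‑methyloct‑5‑en‑1‑ol | OC/C(=C\I)CC/C=C(\C)CCO[Si](C)(C)C(C)(C)C | intermediate
12 | angelic acid, (Z)‑2‑methylbut‑2‑enoic acid | C/C=C(/C)C(=O)O | starting material
13 | (2Z,5E)‑8‑[(tert‑butyldimethylsilyl)oxy]‑2‑(iodomethylidene)‑6‑methyloct‑5‑en‑1‑yl angelate | C/C=C(/C)C(=O)OC/C(=C\I)CC/C=C(\C)CCO[Si](C)(C)C(C)(C)C | intermediate
14 | (2Z,5E)‑8‑hydroxy‑2‑(iodomethylidene)‑6‑methyloct‑5‑en‑1‑yl angelate | C/C=C(/C)C(=O)OC/C(=C\I)CC/C=C(\C)CCO | intermediate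
15 | (2Z,5E)‑2‑(iodomethylidene)‑6‑methyl‑8‑oxooct‑5‑en‑1‑yl angelate | C/C=C(/C)C(=O)OC/C(=C\I)CC/C=C(\C)CC=O | intermediate
16 | (S)‑4‑benzyl‑1,3‑thiazolidine‑2‑thione | S=C1N[C@@H](Cc2ccccc2)CS1 | starting material
17 | 3‑methylbutanoyl chloride | CC(C)CC(=O)Cl | starting material
18 | (S)‑1‑(4‑benzyl‑2‑thioxo‑1,3‑thiazolidin‑3‑yl)‑3‑methylbutan‑1‑one | CC(C)CC(=O)N1[C@@H](Cc2ccccc2)CSC1=S | intermediate
19 | trichlorotitanium (Z)‑enolate of 18 (not isolated) | CC(C)/C=C(\O[Ti](Cl)(Cl)Cl)N1[C@@H](Cc2ccccc2)CSC1=S | intermediate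
20 | syn‑aldol adduct, (2R,3S)‑3‑hydroxy‑2‑isopropyl acyl thiazolidinethione | C/C=C(/C)C(=O)OC/C(=C\I)CC/C=C(\C)C[C@H](O)[C@@H](C(C)C)C(=O)N1[C@@H](Cc2ccccc2)CSC1=S | intermediate
21 | (2R,3S)‑3‑acetoxy‑2‑isopropyl acyl thiazolidinethione | C/C=C(/C)C(=O)OC/C(=C\I)CC/C=C(\C)C[C@H](OC(C)=O)[C@@H](C(C)C)C(=O)N1[C@@H](Cc2ccccc2)CSC1=S | intermediate
22 | (2R,3S,5E,9Z)‑3‑acetoxy‑9‑(angeloyloxymethyl)‑10‑iodo‑5‑methyl‑2‑(propan‑2‑yl)deca‑5,9‑dienal | C/C=C(/C)C(=O)OC/C(=C\I)CC/C=C(\C)C[C@H](OC(C)=O)[C@@H](C(C)C)C=O | intermediate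
23 | C5 alkenylchromium dichloride derived from 22 (not isolated) | C/C=C(/C)C(=O)OC/C(=C\[Cr](Cl)Cl)CC/C=C(\C)C[C@H](OC(C)=O)[C@@H](C(C)C)C=O | intermediate
24 | [(1Z,3S,4S,5S,7E)‑5‑acetoxy‑3‑hydroxy‑7‑methyl‑4‑(propan‑2‑yl)cyclodeca‑1,7‑dien‑1‑yl]methyl (Z)‑2‑methylbut‑2‑enoate | C/C=C(/C)C(=O)OC/C1=C\[C@H](O)[C@H](C(C)C)[C@@H](OC(C)=O)C/C(C)=C/CC1 | target

**Totals and risks**

Total step count: 11.

Longest linear sequence: 10 (steps 1–6 and 8–11).

Steps most likely to fail: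

Step 11. Ten‑membered ring closure competes with oligomerisation. The ring‑forming transition state may also override the ligand and favour the 6R epimer. The fallback sets out from 20 and returns at 24, and it moves the control of C6 from the C–C bond formation to a directed hydride transfer.
- 20 is reduced with LiAlH(Ot‑Bu)3 (2.2 equiv) to the β‑hydroxy aldehyde F1.
- F1 is cyclised with ligand‑free CrCl2/NiCl2 in DMSO at high dilution to the macrocyclic 6,8‑diol F2, whatever the C6 ratio.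
- MnO2 oxidises only the allylic C6 carbinol and gives the β‑hydroxy enone F3.
- An Evans–Tishchenko reduction (SmI2 0.3 equiv, acetaldehyde, THF, −10 °C) passes hydride from the O8 hemiacetal to the same face of C6. This gives the 1,3‑anti (6S) alcohol and leaves the acetate on O8, which is 24.

Step 8. The hindered isovaleryl enolate is slow, 15 can slip into conjugation, and the chelated and open transition states can leak into each other. The fallback sets out from 15 and returns at 22, with a boron enolate and a different acyl‑to‑aldehyde exit.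
- Purchased (R)‑4‑benzyl‑3‑(3‑methylbutanoyl)oxazolidin‑2‑one with Bu2BOTf/Et3N at −78 °C gives the oxazolidinone syn‑aldol adduct F4.
- Hydroxyl‑assisted aminolysis (Me3Al, MeONHMe·HCl, −20 °C) gives the hydroxy Weinreb amide F5.
- Ac2O/pyridine gives the acetoxy Weinreb amide F6.
- Cp2Zr(H)Cl in THF reduces the amide chemoselectively, in the presence of the esters, to 22.

Step 10. The hindered acyl group may need temperatures at which over‑reduction or loss of AcOH from the β‑acetoxy aldehyde sets in. The fallback sets out from 21 and returns at 22, by full reduction followed by neutral re‑oxidation.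
- NaBH4 in THF/EtOH at 0 °C, with short contact to avoid acetyl migration, removes the auxiliary and gives the primary alcohol F7.
- Pyridine‑buffered Dess–Martin periodinane then gives 22.

**Further compounds**
F1 | step 11 | (2R,3S,5E,9Z)‑9‑(angeloyloxymethyl)‑3‑hydroxy‑10‑iodo‑5‑methyl‑2‑(propan‑2‑yl)deca‑5,9‑dienal | C/C=C(/C)C(=O)OC/C(=C\I)CC/C=C(\C)C[C@H](O)[C@@H](C(C)C)C=O
F2 | step 11 | macrocyclic 6,8‑diol, mixture of C6 epimers, (7R,8S) | C/C=C(/C)C(=O)OC/C1=C\C(O)[C@H](C(C)C)[C@@H](O)C/C(C)=C/CC1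
F3 | step 11 | macrocyclic 8‑hydroxy‑6‑oxo enone | C/C=C(/C)C(=O)OC/C1=C\C(=O)[C@H](C(C)C)[C@@H](O)C/C(C)=C/CC1
F4 | step 8 | (R)‑4‑benzyl‑3‑[(2R,3S)‑3‑hydroxy‑2‑isopropyl acyl]oxazolidin‑2‑one syn‑aldol adduct | C/C=C(/C)C(=O)OC/C(=C\I)CC/C=C(\C)C[C@H](O)[C@@H](C(C)C)C(=O)N1[C@H](Cc2ccccc2)COC1=O
F5 | step 8 | (2R,3S)‑3‑hydroxy‑2‑isopropyl N‑methoxy‑N‑methyl amide | C/C=C(/C)C(=O)OC/C(=C\I)CC/C=C(\C)C[C@H](O)[C@@H](C(C)C)C(=O)N(C)OC
F6 | step 8 | (2R,3S)‑3‑acetoxy‑2‑isopropyl N‑methoxy‑N‑methyl amide | C/C=C(/C)C(=O)OC/C(=C\I)CC/C=C(\C)C[C@H](OC(C)=O)[C@@H](C(C)C)C(=O)N(C)OC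
F7 | step 10 | primary alcohol, 3‑acetoxy‑2‑isopropyl deca‑5,9‑dien‑1‑ol with angelate and iodide in place | C/C=C(/C)C(=O)OC/C(=C\I)CC/C=C(\C)C[C@H](OC(C)=O)[C@@H](C(C)C)CO
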